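**Retrosynthetic overview**

- The strategy rests on the only ring, the pyrrole. N1, C2, C3 and the exocyclic formyl carbon form a three-carbon unit bound to nitrogen through its central carbon, which is the skeleton of 2-aminopropane-1,3-diol. C4, C5 and the unbranched C21 chain are the methyl carbon, carbinol carbon and chain of a C23 alkan-2-ol.
- The formyl group is taken back to a hydroxymethyl group, so the last step is an oxidation of a pyrrol-2-ylmethanol.
- The pyrrole is opened at N1–C5 (imine condensation) and C3–C4 (aldol-type bond, the bond that closes the ring), which gives tricosan-2-ol and serinol. Both bonds form in one acceptorless dehydrogenative annulation.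
- Tricosan-2-ol is cut between C3 and C4 into an eicosyl Grignard reagent and propylene oxide.

Key step: step 2

Remark: the target has no stereocentre, so tricosan-2-ol is made and used as the racemate; its carbinol carbon becomes the sp2 ring atom C5.

**Step 1**
Reactants: 1 1-bromoeicosane; 2 propylene oxide (racemic 2-methyloxirane)
Product: 4 racemic tricosan-2-ol, via eicosylmagnesium bromide 3 (not isolated)
Conditions: Mg turnings (1.3 equiv), cat. I2, THF, reflux; then CuI (10 mol%), 2 (1.5 equiv), THF, −20 → 0 °C; 1 M HCl work-up
Reagents that add atoms: none
Why: Magnesium insertion gives Grignard reagent 3, and the CuI-catalysed SN2 opening of the epoxide at its unsubstituted CH2 carbon (Grignard epoxide ring opening) should deliver the C23 secondary alcohol, whose carbinol centre is formed racemic from racemic 2 and is erased in step 2.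

**Step 2**
Reactants: 4 racemic tricosan-2-ol (2.0 equiv, excess recovered); 5 serinol (2-aminopropane-1,3-diol, 1.0 equiv)
Product: 9 (5-henicosyl-1H-pyrrol-2-yl)methanol, via tricosan-2-one 6 (not isolated), via ketimine 7 (not isolated), via imino aldehyde 8 (not isolated)
Conditions: [IrCl(cod)]2 (0.5 mol%), 6-phenyl-N2,N4-bis(diisopropylphosphanyl)-1,3,5-triazine-2,4-diamine (PN5P pincer ligand, 1 mol%), KOtBu (1.1 equiv), THF, 90 °C bath, argon, open to a bubbler, 24 h; water quench; short plug of basic alumina (hexane/EtOAc, 1% Et3N)
Reagents that add atoms: none
Why: The iridium pincer catalyst, activated by KOtBu, dehydrogenates 4 to methyl ketone 6, which condenses with the amine of 5 to ketimine 7 (N1–C5), and a second dehydrogenation of one hydroxymethyl arm gives imino aldehyde 8. Base then forms the aza-enolate of 8 at the methyl carbon, which adds to the aldehyde carbon to make C3–C4; this closure of the five-membered ring is exo-trig at the carbonyl group (the enamine-to-carbonyl closure of the Knorr pyrrole synthesis), and loss of water followed by a proton shift gives the aromatic pyrrole. The closest known reaction type is the acceptorless dehydrogenative coupling of secondary alcohols with 2-aminoalkan-1-ols to 2,5-disubstituted pyrroles under iridium, ruthenium or manganese pincer catalysis, here applied to an amino diol. No stereocentre is formed, since the carbinol carbon of 4 and the central carbon of 5 both become sp2 ring atoms. The step needs closure through the methyl group and not through the C3 methylene of the ketimine, which the preference of metallated ketimines for the less substituted α-carbon and the lower crowding of the resulting 2,5-disubstituted ring should secure; the mirror symmetry of 5 makes the choice of arm irrelevant. The spare arm is kept as the C2 hydroxymethyl group, and any part of it that is dehydrogenated further is already 10, held as its N-potassium salt, so both products converge in step 3.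

**Step 3**
Reactants: 9 (5-henicosyl-1H-pyrrol-2-yl)methanol (used at once after the alumina plug)
Product: 10 5-henicosyl-1H-pyrrole-2-carbaldehyde
Conditions: activated MnO2 (10 equiv), CH2Cl2, rt; filtration through Celite
Reagents that add atoms: none
Why: Activated MnO2 should oxidise the heteroaryl carbinol of 9 selectively to the aldehyde under neutral, heterogeneous conditions that do not trigger azafulvene formation, while the saturated chain is inert and the new formyl group deactivates the pyrrole toward further oxidation (MnO2 oxidation of an activated alcohol).

**Compound list**

1 | 1-bromoeicosane | CCCCCCCCCCCCCCCCCCCCBr | starting material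
2 | propylene oxide (racemic 2-methyloxirane) | CC1CO1 | starting material
3 | eicosylmagnesium bromide | CCCCCCCCCCCCCCCCCCCC[Mg]Br | intermediate
4 | tricosan-2-ol (racemic) | CCCCCCCCCCCCCCCCCCCCCC(C)O | intermediate
5 | serinol (2-aminopropane-1,3-diol) | NC(CO)CO | starting material
6 | tricosan-2-one | CCCCCCCCCCCCCCCCCCCCCC(C)=O | intermediate
7 | 2-(tricosan-2-ylideneamino)propane-1,3-diol (ketimine) | CCCCCCCCCCCCCCCCCCCCCC(C)=NC(CO)CO | intermediate
8 | 3-hydroxy-2-(tricosan-2-ylideneamino)propanal (imino aldehyde, racemic, transient) | CCCCCCCCCCCCCCCCCCCCCC(C)=NC(CO)C=O | intermediate
9 | (5-henicosyl-1H-pyrrol-2-yl)methanol | CCCCCCCCCCCCCCCCCCCCCc1ccc(CO)[nH]1 | intermediate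
10 | 5-henicosyl-1H-pyrrole-2-carbaldehyde | CCCCCCCCCCCCCCCCCCCCCc1ccc(C=O)[nH]1 | target

Total step count: 3
Longest linear sequence: 3 steps (1 → 4 → 9 → 10)

**Steps most likely to fail**

Step 2. Several processes may compete:
- ring closure through the C3 methylene of the ketimine instead of the methyl group;
- self-condensation of dehydrogenated 5 to pyrazines before the ketone captures the amine;
- reduction of ketimine 7 by the iridium hydride to a secondary amine (hydrogen borrowing);
- thermal loss of hydroxide from the product to an azafulvene that oligomerises.

The fallback avoids the dehydrogenative annulation and uses established pyrrole chemistry. It sets out from 1 through its Grignard reagent 3, prepared as in step 1. 1H-Pyrrole-2-carbaldehyde (O=Cc1ccc[nH]1) is deprotonated at nitrogen with NaH in THF at 0 °C and treated with 3, which after a water quench should give 1-(1H-pyrrol-2-yl)henicosan-1-ol F1. The crude carbinol is reduced with LiAlH4 in refluxing THF, which removes the hydroxyl group by way of the azafulvene and hydride addition, as in the reduction of 2-acylpyrroles to 2-alkylpyrroles, to give 2-henicosyl-1H-pyrrole F2. Vilsmeier–Haack formylation (POCl3, DMF, 1,2-dichloroethane, 0 °C → rt, then aqueous NaOAc) at the free α-position should give the aldehyde directly. The fallback rejoins the route at 10 and bypasses steps 2 and 3.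

Step 3. The electron-rich, N-unprotected carbinol 9 may ionise to an azafulvene on the oxide surface or on concentration and then oligomerise to dipyrromethane-type material; oxidation of the waxy substrate on the heterogeneous reagent may also stay incomplete. The fallback carries the formyl group from the start, so that no hydroxymethylpyrrole is handled. It sets out from 1. Heating 1 with PPh3 in refluxing MeCN gives eicosyl(triphenyl)phosphonium bromide F3. Its ylide (NaN(SiMe3)2, THF, −78 → 0 °C) is added to the sodium salt of 1H-pyrrole-2,5-dicarbaldehyde (O=Cc1ccc(C=O)[nH]1, 2 equiv, pre-treated with NaH) in a Wittig mono-olefination. This should give 5-[(Z)-henicos-1-en-1-yl]-1H-pyrrole-2-carbaldehyde F4, whose alkene geometry is immaterial. Hydrogenation of the side-chain alkene (H2 1 atm, Pd/C, EtOAc, rt) leaves the vinylogous formamide untouched and returns to the route at 10.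

Step 1. Wurtz homocoupling of 1 may occur during magnesium insertion, the long-chain Grignard reagent 3 may precipitate at low temperature, and bromide may open the epoxide to a bromohydrin in place of carbon–carbon bond formation. The fallback is an acetoacetic ester synthesis that sets out from 1. Alkylation of ethyl acetoacetate (CCOC(=O)CC(C)=O) with 1 (NaOEt, EtOH, reflux) gives ethyl 2-acetyldocosanoate F5. Saponification and decarboxylation (aqueous NaOH, EtOH, reflux; then H2SO4, heat) give tricosan-2-one 6. NaBH4 (THF/EtOH, rt) reduces 6 to 4, where the route is rejoined.

**Further compounds**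

F1 | step 2 | 1-(1H-pyrrol-2-yl)henicosan-1-ol (racemic) | CCCCCCCCCCCCCCCCCCCCC(O)c1ccc[nH]1
F2 | step 2 | 2-henicosyl-1H-pyrrole | CCCCCCCCCCCCCCCCCCCCCc1ccc[nH]1
F3 | step 3 | eicosyl(triphenyl)phosphonium bromide | CCCCCCCCCCCCCCCCCCCC[P+](c1ccccc1)(c1ccccc1)c1ccccc1.[Br-]
F4 | step 3 | 5-[(Z)-henicos-1-en-1-yl]-1H-pyrrole-2-carbaldehyde | CCCCCCCCCCCCCCCCCCC/C=C\c1ccc(C=O)[nH]1
F5 | step 1 | ethyl 2-acetyldocosanoate (racemic) | CCCCCCCCCCCCCCCCCCCCC(C(C)=O)C(=O)OCC
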